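## Structural features

The target is a 2-arylchroman-4-one of the dihydroflavonol 3-methyl ether type: aromatic ring A is fused through C4a–C8a to the dihydropyranone ring C, and ring B is joined to C2 by a single C–C bond. Ring A is hexasubstituted, with a free 5-OH, a free 6-OH and a 7-OMe in a row, a lone hydrogen at C8, the ether oxygen O1 at C8a and the C4 carbonyl at C4a; ring B is a 2,3-dihydroxy-4-methoxyphenyl group. The only stereocentres are the adjacent C2 (benzylic, bound to O1) and C3 (methoxy-bearing, alpha to the C4 ketone), both R, which places the aryl and methoxy groups trans and diequatorial. Fragile points are the two air-sensitive catechols, the enolisable C3–H, and the benzylic C2–O1 bond, which can open by beta-elimination from a C3 enolate or with help from the ortho 2'-hydroxyl, so base and prolonged heat threaten both stereocentres. The real difficulty is the regiodefined, differentiated oxygen pattern of ring A (which of three neighbouring oxygens is methylated), together with keeping the trans C2/C3 pair intact to the end. The key step uses the fact that C5–C8 with their three oxygens correspond to a 1,2,3-trioxygenated butadiene, while C4a=C8a, flanked by the C4 carbonyl and O1, corresponds to the enol ether double bond of a dihydropyran-4-one whose C4a carbon can carry bromine as the leaving group that fixes the aromatic oxidation level.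

## Logic of the disconnections

**19 to 18.** The three benzylic O–CH2Ph bonds at O6, O2' and O3' are cut. Three of the four phenols need protection during assembly, and choosing benzyl for all three means one neutral hydrogenolysis releases both catechols at the very end. The 5-OH needs no protection because it emerges hydrogen-bonded to the C4 carbonyl. The forward step must spare the benzylic C2–O1 bond and the ketone and must avoid base.

**18 to 9 and 15.** The C4a–C5 and C8–C8a bonds are cut, which removes ring A altogether. The oxygen pattern is then written into diene 15 (ketene acetal carbon becomes C5–OH, benzyloxy carbon C6, methoxy carbon C7, CH2 becomes C8–H), and both stereocentres sit in enone 9. Structures 9, 15 and 18 were checked atom by atom against 19 and need no correction. The forward step demands that the CH2 terminus of 15 bonds to the beta carbon of 9, that the weakly electrophilic beta-alkoxy enone reacts at all, and that the adduct aromatises without base. One point of mechanism is sharpened: in the cis-fused adduct the bromine and the C8a hydrogen are cis, so HBr cannot leave by anti elimination. It is expected to leave after enolisation towards C8, by ionisation of the then allylic C4a–Br bond and loss of the C8a proton.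

**15 to 13 to 12 to 10.** The O–Si bond (with the gamma C–H) is cut, then the enol O–CH3 bond, then the C2–C3 bond of the butanoate. This reduces the diene to ester 10, which already carries the benzyloxy group destined for O6, plus an acetyl donor. The forward steps demand C-acylation of a glycolate enolate without self-condensation, O- rather than C-methylation, and gamma-deprotonation of a tetrasubstituted enol ether.

**9 to 8.** The C5–Br bond is cut. Bromine is put on last, at the nucleophilic alpha carbon of the vinylogous ester, so no earlier step has to tolerate a vinyl bromide. The forward step demands chemoselectivity over the electron-rich ring B.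

**8 to 7 to 5.** The O–CH3 bond at O3 and then the C3–O bond are cut. The C3 oxygen is introduced on the ring, where the C2 aryl group directs it trans. A diene analogous to 3 that already carries the methoxy group was considered and set aside: its endo cycloaddition would give the 2,3-cis adduct, and correcting C3 afterwards by enolisation would expose C2 to ring opening. The forward steps demand a short-lived, cold enolate and a non-basic methylation.

**5 to 2 and 3.** The C2–C3 and O1–C6 bonds of the pyranone are cut (hetero-Diels–Alder). This leaves aldehyde 2 and commercial diene 3 and puts the whole burden of absolute configuration on one catalytic step. Compound 5 is 2S although its C2 has the same spatial arrangement as the 2R centre of 7 to 19, because C3 outranks the aryl group only once it bears oxygen.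

**2 to 1.** The two O–benzyl bonds are cut, leading to commercial catechol aldehyde 1.

## Other disconnections considered

**Alternative 1:** The cut is the C3–C4 bond of ring C.
- Forward step: seco acid A2 already holds the O1–C2 aryl ether and an S-ethyl thioester on ring A. Under visible light with Ir[dF(CF3)ppy]2(dtbbpy)PF6 it would be decarboxylated to the alpha-methoxy radical at C3. NiCl2·glyme with 4,4'-di-tert-butyl-2,2'-bipyridine would take up the thioester and join acyl group and radical, closing ring C as ketone A1.
- In favour: ring A enters as an intact, fully oxygenated arene, so no regiochemical question arises on ring A. On this point it is better than the chosen plan, which rests on the orientation of a cycloaddition. The conditions are neutral and at room temperature, and alpha-alkoxy acids are good radical precursors.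
- Against: the radical carbon carries a beta-aryloxy group, and once it is bound to nickel, beta-elimination of the ring A phenoxide competes with C–C bond formation. The thioester lies between two ortho substituents. C3 is made from a planar radical, so the trans relation must come from the ring closure itself or from later enolisation next to the labile C2. A1 keeps a 5-methoxy group that must be cleaved selectively. A2 needs an enantioselective synthesis of a hindered benzylic aryl ether.
- Comparison: both plans reach the same ring C and the same benzyl pattern, and both key steps leave C2 untouched, so they are equal there. Mechanistically the chosen plan uses a pericyclic annulation with a clear polarity argument, while this one needs a ring-closing radical–acyl coupling that must outrun a beta-elimination. In steps it is not shorter: one extra deprotection follows A1, and the route to A2 is at least as long as that to 9 plus 15.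

**Alternative 2:** The cuts are O1–C2 and C3–C4.
- Forward step: salicylaldehyde A4 and trimethyl orthoformate would give, under a chiral phosphoric acid, a 4-methoxy ortho-quinone methide. This would add styrylboronate A5 (available from 2), closing ring C as boronate A3 (2,3-trans, 2S,3S by the sequence rules because boron changes the priorities).
- In favour: both stereocentres of ring C are made in one catalytic step, the trans relation is copied from the E alkene, and oxidation of C–B to C–O goes with retention. This is better than the chosen plan, which sets C2 and C3 in two separate steps. The two fragments are simple and the union is convergent.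
- Against: A3 has C4 at the alcohol level as a methyl ether, so C–B oxidation, O-methylation, oxidation at C4, 5-O-demethylation and hydrogenolysis must follow. Oxidising the C4 benzylic ether in the presence of the even more activated C2–H is a serious selectivity problem. The quinone methide bears three donor oxygens and is a weak electrophile, while an alkenylboronate is not an electron-rich partner. A stepwise cationic course would loosen the stereospecificity.
- Comparison: structurally it builds ring C on a finished ring A, the reverse of the chosen plan. In stereocontrol it is the better plan on paper. In redox and step economy after the key step it is clearly worse (about five steps against one).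

**Alternative 3:** The cut is O1–C8a.
- Forward step: open-chain catechol ketone A7 (ring A and ring B both from the 2,3-dioxygenated 4-methoxyphenyl unit of 1) would be oxidised with Ag2O or NaIO4 to the ring A ortho-quinone. The C2 hydroxyl would add to C8a, which is beta both to the quinone carbonyl at C5 and to the C4 ketone, and tautomerisation would give catechol A6.
- In favour: only the six-membered mode of addition is geometrically possible, so regiochemistry is not in doubt. Ring A needs no protecting group, and A6 is one hydrogenolysis from 19, equal to the chosen plan after the key step. One building block serves both rings, so the overall step count is probably lower than in the chosen plan; on this point it is better.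
- Against: A6 has one more donor oxygen than A7 and is the more easily oxidised catechol, so over-oxidation by the oxidant or by the intermediate quinone is to be expected. An acyl ortho-quinone is also open to water and to dimerisation. The beta-hydroxy ketone can undergo retro-aldol cleavage. C2 and C3 must be set in an acyclic anti aldol of an alpha-methoxy aryl ketone, whose C3 is configurationally labile, whereas the chosen plan sets them on a ring that enforces trans. Ring A also needs temporary protection during that aldol.
- Comparison: mechanistically it is a polar oxidation and conjugate addition, against a cycloaddition and elimination. It is shorter and more atom-economical, but its key step depends on stopping an oxidation at a product that is more oxidisable than the substrate, a risk the chosen plan does not carry.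

Key step: step 9

Assumption (sense of induction): the (S,S) enantiomer of the chromium salen catalyst is taken to deliver the 2S pyranone from an aryl aldehyde, by analogy with the sense known for its antipode with benzaldehyde; should the sense be opposite for 2, the (R,R) catalyst is used and nothing else changes.

## Route

Step 1
Reactants: 1 2,3-dihydroxy-4-methoxybenzaldehyde
Product: 2 2,3-bis(benzyloxy)-4-methoxybenzaldehyde
Conditions: BnBr (2.5 equiv), K2CO3, DMF, 60 °C
Reagents that add atoms: benzyl bromide, BrCc1ccccc1
Why: Williamson ether synthesis on both phenols; DMF and gentle heat are chosen because the 2-hydroxyl is hydrogen-bonded to the aldehyde and reacts slowly.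

Step 2
Reactants: 2 2,3-bis(benzyloxy)-4-methoxybenzaldehyde; 3 (E)-1-methoxy-3-(trimethylsilyloxy)buta-1,3-diene
Product: 5 (2S)-2-[2,3-bis(benzyloxy)-4-methoxyphenyl]-2,3-dihydro-4H-pyran-4-one, via silyl enol ether cycloadduct 4 (not isolated)
Conditions: (S,S)-[N,N'-bis(3,5-di-tert-butylsalicylidene)cyclohexane-1,2-diaminato]CrBF4 (5 mol%), 4 Å MS, t-BuOMe, −30 °C to rt; then TFA, CH2Cl2, 0 °C
Reagents that add atoms: none
Why: Catalytic enantioselective hetero-Diels–Alder reaction of an aldehyde with a 1-methoxy-3-silyloxy diene; the chiral chromium salen Lewis acid binds the aldehyde and leaves one carbonyl face open to the diene, which sets C2. Acid then cleaves the silyl enol ether and eliminates methanol to give the enone.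

Step 3
Reactants: 5 (2S)-2-[2,3-bis(benzyloxy)-4-methoxyphenyl]-2,3-dihydro-4H-pyran-4-one
Product: 7 (2R,3R)-2-[2,3-bis(benzyloxy)-4-methoxyphenyl]-3-hydroxy-2,3-dihydro-4H-pyran-4-one, via sodium enolate 6 (not isolated)
Conditions: NaN(SiMe3)2, THF, −78 °C; then 2-(phenylsulfonyl)-3-phenyloxaziridine, −78 °C; aq NH4Cl
Reagents that add atoms: 2-(phenylsulfonyl)-3-phenyloxaziridine, O=S(=O)(c1ccccc1)N1OC1c1ccccc1
Why: Enolate hydroxylation with an N-sulfonyloxaziridine; C3 is the only enolisable position, and the oxidant should approach the enolate face anti to the C2 aryl group, which sets C3 trans (also the more stable diequatorial isomer). The low temperature and short enolate lifetime are meant to suppress beta-elimination of O1.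

Step 4
Reactants: 7 (2R,3R)-2-[2,3-bis(benzyloxy)-4-methoxyphenyl]-3-hydroxy-2,3-dihydro-4H-pyran-4-one
Product: 8 (2R,3R)-2-[2,3-bis(benzyloxy)-4-methoxyphenyl]-3-methoxy-2,3-dihydro-4H-pyran-4-one
Conditions: MeI (excess), Ag2O, 4 Å MS, CH2Cl2, rt, dark
Reagents that add atoms: iodomethane, CI
Why: Purdie methylation; the silver-assisted alkylation needs no strong base, so the alpha-hydroxy ketone is not enolised and C2 and C3 are kept, in the way the 3-hydroxyl of dihydroflavonols is methylated.

Step 5
Reactants: 8 (2R,3R)-2-[2,3-bis(benzyloxy)-4-methoxyphenyl]-3-methoxy-2,3-dihydro-4H-pyran-4-one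
Product: 9 (2R,3R)-2-[2,3-bis(benzyloxy)-4-methoxyphenyl]-5-bromo-3-methoxy-2,3-dihydro-4H-pyran-4-one
Conditions: NBS (1.05 equiv), CH2Cl2, 0 °C, dark
Reagents that add atoms: N-bromosuccinimide, O=C1CCC(=O)N1Br
Why: Electrophilic alpha-bromination of a vinylogous ester: bromine adds to the nucleophilic C5, and the O1-stabilised cation loses the C5 proton. In a non-polar solvent at 0 °C without acid the enol ether carbon should react well before ring B, and no base is present to touch C3.

Step 6
Reactants: 10 methyl (benzyloxy)acetate
Product: 12 methyl 2-(benzyloxy)-3-oxobutanoate, via lithium ester enolate 11 (not isolated)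
Conditions: LiN(iPr)2, THF, −78 °C; then MeC(O)N(OMe)Me, −78 to 0 °C; aq NH4Cl
Reagents that add atoms: N-methoxy-N-methylacetamide, CC(=O)N(C)OC
Why: Crossed Claisen-type C-acylation of a lithium ester enolate by an N-methoxy-N-methylamide, which does not add twice; adding the ester slowly to cold base limits self-condensation.

Step 7
Reactants: 12 methyl 2-(benzyloxy)-3-oxobutanoate
Product: 13 methyl 2-(benzyloxy)-3-methoxybut-2-enoate
Conditions: HC(OMe)3, H2SO4 (cat.), MeOH, 50 °C
Reagents that add atoms: trimethyl orthoformate, COC(OC)OC
Why: Acid-catalysed ketalisation with the orthoformate followed by loss of methanol gives the beta-methoxy enoate, the standard O-methylation of a beta-keto ester. The alkene geometry is irrelevant because this bond becomes the central single bond of the diene.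

Step 8
Reactants: 13 methyl 2-(benzyloxy)-3-methoxybut-2-enoate
Product: 15 {[2-(benzyloxy)-1,3-dimethoxybuta-1,3-dien-1-yl]oxy}trimethylsilane, via lithium dienolate 14 (not isolated)
Conditions: LiN(iPr)2, THF, −78 °C; then Me3SiCl, −78 °C to rt; filtration under argon, used crude
Reagents that add atoms: chlorotrimethylsilane, C[Si](C)(C)Cl
Why: Vinylogous (gamma) deprotonation of a 3-alkoxy enoate and O-silylation of the dienolate, the usual way to 1,3-dialkoxy-1-silyloxy dienes; there is no alpha hydrogen, so only the methyl group can be deprotonated.

Step 9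
Reactants: 9 (2R,3R)-2-[2,3-bis(benzyloxy)-4-methoxyphenyl]-5-bromo-3-methoxy-2,3-dihydro-4H-pyran-4-one; 15 {[2-(benzyloxy)-1,3-dimethoxybuta-1,3-dien-1-yl]oxy}trimethylsilane
Product: 18 (2R,3R)-6-(benzyloxy)-2-[2,3-bis(benzyloxy)-4-methoxyphenyl]-5-hydroxy-3,7-dimethoxychroman-4-one, via bromo ketal cycloadduct 16 (not isolated), via bromo diketone 17 (not isolated)
Conditions: 15 (3 equiv), toluene, 90 °C, sealed tube; then SiO2, wet CH2Cl2, rt
Reagents that add atoms: none
Why: Proposed new method: the electron-rich diene 15, whose CH2 terminus is its most nucleophilic carbon (pushed by the ketene acetal oxygens and by the adjacent methoxy group), should add to the bromo enone 9 in a thermal, strongly asynchronous [4+2] cycloaddition, the CH2 carbon bonding to the beta carbon C6 of 9 (future C8a) and the ketene acetal carbon to the bromine-bearing C5 (future C4a) to give the cis-fused adduct 16. Loss of Me3SiOMe from the mixed ketal gives 17; enolisation towards C8 then makes the C4a–Br bond allylic, bromide ionises with support from the 6-benzyloxy group, and loss of the C8a proton gives the phenol, a stepwise path that is needed because Br and H are cis in 16. The closest known reaction type is the cycloaddition of 1,1-dioxygenated silyl ketene acetal dienes with alpha-halo quinones and alpha-halo enones followed by loss of hydrogen halide and alcohol to regiodefined phenols; new here is a beta-alkoxy enone (vinylogous ester) on a chiral dihydropyranone as the dienophile. Ring A is closed as a six-membered carbocycle by intermolecular [4+2] annulation, both of its new bonds (C4a–C5 and C8–C8a) being made in the one operation; should the addition be stepwise, a Mukaiyama–Michael addition at C6 followed by six-membered closure of the bromo enolate leads to the same 16. No new stereocentre survives, since C4a, C5 and C8a of 16 are flattened on aromatisation, and C2 and C3 are spectators set in steps 2 and 3. The selectivity needed is regiochemical (5-OH next to the C4 carbonyl, 7-OMe next to C8) and is secured by the polarity match of the CH2 terminus with the beta carbon and by the bromine sitting on the alpha carbon; the bromine also lowers the acceptor orbital of the sluggish vinylogous ester and supplies the oxidation level, so no oxidant is required. No base is added and the excess diene takes up the acid released, so C3 is not enolised and C2–O1 is not opened.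

Step 10
Reactants: 18 (2R,3R)-6-(benzyloxy)-2-[2,3-bis(benzyloxy)-4-methoxyphenyl]-5-hydroxy-3,7-dimethoxychroman-4-one
Product: 19 (2R,3R)-2-(2,3-dihydroxy-4-methoxyphenyl)-5,6-dihydroxy-3,7-dimethoxychroman-4-one
Conditions: H2 (1 atm), 10% Pd/C, EtOAc–MeOH, rt
Reagents that add atoms: none
Why: Hydrogenolysis of three aryl benzyl ethers over palladium on carbon; the neutral conditions at room temperature should leave the ketone, the cyclic benzylic C2–O1 ether and both stereocentres untouched if the reaction is stopped after uptake of three equivalents and worked up under argon.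

## Compound list

1 | 2,3-dihydroxy-4-methoxybenzaldehyde | COc1ccc(C=O)c(O)c1O | starting material
2 | 2,3-bis(benzyloxy)-4-methoxybenzaldehyde | COc1ccc(C=O)c(OCc2ccccc2)c1OCc1ccccc1 | intermediate
3 | (E)-1-methoxy-3-(trimethylsilyloxy)buta-1,3-diene | CO/C=C/C(=C)O[Si](C)(C)C | starting material
4 | (2S)-2-[2,3-bis(benzyloxy)-4-methoxyphenyl]-6-methoxy-4-(trimethylsilyloxy)-3,6-dihydro-2H-pyran (C6 epimers) | COc1ccc([C@H]2OC(OC)C=C(O[Si](C)(C)C)C2)c(OCc2ccccc2)c1OCc1ccccc1 | intermediate
5 | (2S)-2-[2,3-bis(benzyloxy)-4-methoxyphenyl]-2,3-dihydro-4H-pyran-4-one | COc1ccc([C@H]2OC=CC(=O)C2)c(OCc2ccccc2)c1OCc1ccccc1 | intermediate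
6 | sodium (2S)-2-[2,3-bis(benzyloxy)-4-methoxyphenyl]-2H-pyran-4-olate | COc1ccc([C@H]2OC=CC([O-])=C2)c(OCc2ccccc2)c1OCc1ccccc1.[Na+] | intermediate
7 | (2R,3R)-2-[2,3-bis(benzyloxy)-4-methoxyphenyl]-3-hydroxy-2,3-dihydro-4H-pyran-4-one | COc1ccc([C@H]2OC=CC(=O)[C@@H]2O)c(OCc2ccccc2)c1OCc1ccccc1 | intermediate
8 | (2R,3R)-2-[2,3-bis(benzyloxy)-4-methoxyphenyl]-3-methoxy-2,3-dihydro-4H-pyran-4-one | COc1ccc([C@H]2OC=CC(=O)[C@@H]2OC)c(OCc2ccccc2)c1OCc1ccccc1 | intermediate
9 | (2R,3R)-2-[2,3-bis(benzyloxy)-4-methoxyphenyl]-5-bromo-3-methoxy-2,3-dihydro-4H-pyran-4-one | COc1ccc([C@H]2OC=C(Br)C(=O)[C@@H]2OC)c(OCc2ccccc2)c1OCc1ccccc1 | intermediate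
10 | methyl (benzyloxy)acetate | COC(=O)COCc1ccccc1 | starting material
11 | lithium enolate of methyl (benzyloxy)acetate | [Li+].COC([O-])=COCc1ccccc1 | intermediate
12 | methyl 2-(benzyloxy)-3-oxobutanoate (racemic) | COC(=O)C(OCc1ccccc1)C(C)=O | intermediate
13 | methyl 2-(benzyloxy)-3-methoxybut-2-enoate (E/Z mixture) | COC(=O)C(OCc1ccccc1)=C(C)OC | intermediate
14 | lithium 2-(benzyloxy)-1,3-dimethoxybuta-1,3-dien-1-olate | [Li+].COC([O-])=C(OCc1ccccc1)C(=C)OC | intermediate
15 | {[2-(benzyloxy)-1,3-dimethoxybuta-1,3-dien-1-yl]oxy}trimethylsilane | C=C(OC)C(OCc1ccccc1)=C(OC)O[Si](C)(C)C | intermediate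
16 | (2R,3R)-6-(benzyloxy)-2-[2,3-bis(benzyloxy)-4-methoxyphenyl]-4a-bromo-3,5,7-trimethoxy-5-(trimethylsilyloxy)-2,3,4a,5,8,8a-hexahydro-4H-chromen-4-one (cis-fused, C5 epimers) | COc1ccc([C@H]2OC3CC(OC)=C(OCc4ccccc4)C(OC)(O[Si](C)(C)C)C3(Br)C(=O)[C@@H]2OC)c(OCc2ccccc2)c1OCc1ccccc1 | intermediate
17 | (2R,3R)-6-(benzyloxy)-2-[2,3-bis(benzyloxy)-4-methoxyphenyl]-4a-bromo-3,7-dimethoxy-2,3,8,8a-tetrahydro-4H-chromene-4,5(4aH)-dione (cis-fused) | COc1ccc([C@H]2OC3CC(OC)=C(OCc4ccccc4)C(=O)C3(Br)C(=O)[C@@H]2OC)c(OCc2ccccc2)c1OCc1ccccc1 | intermediate
18 | (2R,3R)-6-(benzyloxy)-2-[2,3-bis(benzyloxy)-4-methoxyphenyl]-5-hydroxy-3,7-dimethoxychroman-4-one | COc1ccc([C@H]2Oc3cc(OC)c(OCc4ccccc4)c(O)c3C(=O)[C@@H]2OC)c(OCc2ccccc2)c1OCc1ccccc1 | intermediate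
19 | (2R,3R)-2-(2,3-dihydroxy-4-methoxyphenyl)-5,6-dihydroxy-3,7-dimethoxychroman-4-one | COc1ccc([C@H]2Oc3cc(OC)c(O)c(O)c3C(=O)[C@@H]2OC)c(O)c1O | target

## Step count and least certain steps

Total: 10 steps. Longest linear sequence: 7 steps from 1 (steps 1, 2, 3, 4, 5, 9, 10); the diene branch (steps 6, 7, 8) joins at step 9.

**Step 9 (bears the label).** Most likely failure: the beta-alkoxy enone is too weak an acceptor, so the diene is consumed by protodesilylation and oligomerisation before it adds. A second failure mode is misdirected aromatisation of the adduct, with reductive loss of bromine in place of loss of HBr. The fallback uses known flavonoid chemistry and buys ring A intact. It sets out from 2 and commercial 1-(2-hydroxy-4,6-dimethoxyphenyl)ethanone and comes back at 18. Elbs persulfate oxidation of the ketone (K2S2O8, aq NaOH, then HCl) should give 1-(3,6-dihydroxy-2,4-dimethoxyphenyl)ethanone F1. Its non-chelated hydroxyl is benzylated (BnBr, K2CO3, acetone) to 1-[3-(benzyloxy)-6-hydroxy-2,4-dimethoxyphenyl]ethanone F2. Chloromethyl methyl ether and NaH in DMF give 1-[3-(benzyloxy)-2,4-dimethoxy-6-(methoxymethoxy)phenyl]ethanone F3. Claisen–Schmidt condensation of F3 with 2 (KOH, EtOH) gives (E)-1-[3-(benzyloxy)-2,4-dimethoxy-6-(methoxymethoxy)phenyl]-3-[2,3-bis(benzyloxy)-4-methoxyphenyl]prop-2-en-1-one F4. Julia–Colonna epoxidation (poly-L-leucine, urea–H2O2, DBU, THF) gives [(2R,3S)-3-[2,3-bis(benzyloxy)-4-methoxyphenyl]oxiran-2-yl][3-(benzyloxy)-2,4-dimethoxy-6-(methoxymethoxy)phenyl]methanone F5. HCl in MeOH–THF removes the methoxymethyl group, and the freed phenol opens the epoxide at the benzylic carbon with inversion to give (2R,3R)-6-(benzyloxy)-2-[2,3-bis(benzyloxy)-4-methoxyphenyl]-3-hydroxy-5,7-dimethoxychroman-4-one F6. Purdie methylation (MeI, Ag2O) gives (2R,3R)-6-(benzyloxy)-2-[2,3-bis(benzyloxy)-4-methoxyphenyl]-3,5,7-trimethoxychroman-4-one F7, the same compound as A1. Chelation-directed cleavage of its 5-methoxy group with MgI2·OEt2 in THF–toluene gives 18.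

**Step 3.** Most likely failure: beta-elimination of O1 from the enolate (ring opening, with erosion of the C2 configuration on reclosure), and addition of the enolate to the sulfonylimine formed from the oxidant. The fallback replaces enolate oxidation by a radical alpha'-acetoxylation. It sets out from 5 and comes back at 7. Mn(OAc)3·2H2O in benzene at reflux should give the trans acetate (2R,3R)-2-[2,3-bis(benzyloxy)-4-methoxyphenyl]-4-oxo-3,4-dihydro-2H-pyran-3-yl acetate F8. Brief methanolysis (K2CO3 cat., MeOH, −10 °C) then gives 7.

**Step 5.** Most likely failure: competing electrophilic bromination of the trialkoxyphenyl ring B, or radical attack at a benzylic position. The fallback puts the halogen in by a nucleophile-mediated path that an arene cannot follow. It sets out from 8 and comes back at 18. I2 and pyridine in CH2Cl2 at rt should give (2R,3R)-2-[2,3-bis(benzyloxy)-4-methoxyphenyl]-5-iodo-3-methoxy-2,3-dihydro-4H-pyran-4-one F9. F9 is then taken through step 9 in place of 9, with HI lost instead of HBr, to give 18.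

**Step 6.** Most likely failure: self-condensation of the glycolate enolate, or proton transfer to the amide in place of C-acylation. The fallback makes the same C–C bond by aldol addition and adjusts the oxidation level afterwards. It sets out from 10 and comes back at 12. The enolate of 10 (LiN(iPr)2, THF, −78 °C) is added to acetaldehyde to give methyl 2-(benzyloxy)-3-hydroxybutanoate F10 as a diastereomer mixture. Dess–Martin oxidation then gives 12.

## Further compounds

F1 | step 9 | 1-(3,6-dihydroxy-2,4-dimethoxyphenyl)ethanone | CC(=O)c1c(O)cc(OC)c(O)c1OC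
F2 | step 9 | 1-[3-(benzyloxy)-6-hydroxy-2,4-dimethoxyphenyl]ethanone | CC(=O)c1c(O)cc(OC)c(OCc2ccccc2)c1OC
F3 | step 9 | 1-[3-(benzyloxy)-2,4-dimethoxy-6-(methoxymethoxy)phenyl]ethanone | CC(=O)c1c(OCOC)cc(OC)c(OCc2ccccc2)c1OC
F4 | step 9 | (E)-1-[3-(benzyloxy)-2,4-dimethoxy-6-(methoxymethoxy)phenyl]-3-[2,3-bis(benzyloxy)-4-methoxyphenyl]prop-2-en-1-one | COCOc1cc(OC)c(OCc2ccccc2)c(OC)c1C(=O)/C=C/c1ccc(OC)c(OCc2ccccc2)c1OCc1ccccc1
F5 | step 9 | [(2R,3S)-3-[2,3-bis(benzyloxy)-4-methoxyphenyl]oxiran-2-yl][3-(benzyloxy)-2,4-dimethoxy-6-(methoxymethoxy)phenyl]methanone | COCOc1cc(OC)c(OCc2ccccc2)c(OC)c1C(=O)[C@@H]1O[C@H]1c1ccc(OC)c(OCc2ccccc2)c1OCc1ccccc1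
F6 | step 9 | (2R,3R)-6-(benzyloxy)-2-[2,3-bis(benzyloxy)-4-methoxyphenyl]-3-hydroxy-5,7-dimethoxychroman-4-one | COc1ccc([C@H]2Oc3cc(OC)c(OCc4ccccc4)c(OC)c3C(=O)[C@@H]2O)c(OCc2ccccc2)c1OCc1ccccc1
F7 | step 9 | (2R,3R)-6-(benzyloxy)-2-[2,3-bis(benzyloxy)-4-methoxyphenyl]-3,5,7-trimethoxychroman-4-one | COc1ccc([C@H]2Oc3cc(OC)c(OCc4ccccc4)c(OC)c3C(=O)[C@@H]2OC)c(OCc2ccccc2)c1OCc1ccccc1
F8 | step 3 | (2R,3R)-2-[2,3-bis(benzyloxy)-4-methoxyphenyl]-4-oxo-3,4-dihydro-2H-pyran-3-yl acetate | COc1ccc([C@H]2OC=CC(=O)[C@@H]2OC(C)=O)c(OCc2ccccc2)c1OCc1ccccc1
F9 | step 5 | (2R,3R)-2-[2,3-bis(benzyloxy)-4-methoxyphenyl]-5-iodo-3-methoxy-2,3-dihydro-4H-pyran-4-one | COc1ccc([C@H]2OC=C(I)C(=O)[C@@H]2OC)c(OCc2ccccc2)c1OCc1ccccc1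
F10 | step 6 | methyl 2-(benzyloxy)-3-hydroxybutanoate (diastereomer mixture) | COC(=O)C(OCc1ccccc1)C(C)O
A1 | alternative 1 | (2R,3R)-6-(benzyloxy)-2-[2,3-bis(benzyloxy)-4-methoxyphenyl]-3,5,7-trimethoxychroman-4-one | COc1ccc([C@H]2Oc3cc(OC)c(OCc4ccccc4)c(OC)c3C(=O)[C@@H]2OC)c(OCc2ccccc2)c1OCc1ccccc1
A2 | alternative 1 | (3R)-3-{4-(benzyloxy)-2-[(ethylsulfanyl)carbonyl]-3,5-dimethoxyphenoxy}-3-[2,3-bis(benzyloxy)-4-methoxyphenyl]-2-methoxypropanoic acid (C2 epimers) | COc1ccc([C@@H](Oc2cc(OC)c(OCc3ccccc3)c(OC)c2C(=O)SCC)C(OC)C(O)=O)c(OCc2ccccc2)c1OCc1ccccc1
A3 | alternative 2 | (2S,3S)-6-(benzyloxy)-2-[2,3-bis(benzyloxy)-4-methoxyphenyl]-4,5,7-trimethoxy-3-(4,4,5,5-tetramethyl-1,3,2-dioxaborolan-2-yl)chromane (2,3-trans, C4 epimers) | COc1ccc([C@H]2Oc3cc(OC)c(OCc4ccccc4)c(OC)c3C(OC)[C@@H]2B5OC(C)(C)C(C)(C)O5)c(OCc2ccccc2)c1OCc1ccccc1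
A4 | alternative 2 | 3-(benzyloxy)-6-hydroxy-2,4-dimethoxybenzaldehyde | COc1cc(O)c(C=O)c(OC)c1OCc1ccccc1
A5 | alternative 2 | 2-{(E)-2-[2,3-bis(benzyloxy)-4-methoxyphenyl]ethenyl}-4,4,5,5-tetramethyl-1,3,2-dioxaborolane | COc1ccc(/C=C/B2OC(C)(C)C(C)(C)O2)c(OCc2ccccc2)c1OCc1ccccc1
A6 | alternative 3 | (2R,3R)-2-[2,3-bis(benzyloxy)-4-methoxyphenyl]-5,6-dihydroxy-3,7-dimethoxychroman-4-one | COc1ccc([C@H]2Oc3cc(OC)c(O)c(O)c3C(=O)[C@@H]2OC)c(OCc2ccccc2)c1OCc1ccccc1
A7 | alternative 3 | (2R,3R)-3-[2,3-bis(benzyloxy)-4-methoxyphenyl]-1-(2,3-dihydroxy-4-methoxyphenyl)-3-hydroxy-2-methoxypropan-1-one | COc1ccc([C@@H](O)[C@@H](OC)C(=O)c2ccc(OC)c(O)c2O)c(OCc2ccccc2)c1OCc1ccccc1
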